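**Remark (assumption on the chemistry):** the target is taken as (2S,3S,5S)-5-bromo-2-[(1R,3S,4S)-4-bromo-3-chloro-4-methylcyclohexyl]-2,6,6-trimethyloxan-3-ol. Locants C2–C6/O1 (oxane) and C1'–C6' (cyclohexane) in the discussion are those of this name; intermediates keep their own systematic numbering. The tertiary bromide is assumed to survive neutral or weakly basic, non-ionizing conditions, because the vicinal chlorine retards its ionization. In the SMILES of titanium compounds the cyclopentadienyl rings are drawn σ-bonded through one carbon, and the Tebbe reagent is drawn in its open form with the chloride on titanium (the Ti–Cl–Al bridge is not drawn).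

## Retrosynthetic overview

1. Target ⇐ anti addition of OH (to C3) and CH3 (to C2) across the C2=C3 enol ether of a 3,4-dihydro-2H-pyran (dimethyldioxirane, then MeMgCl); the C5–Br stereocentre steers both new centres.
2. Dihydropyran ⇐ tert-alkyl ester with a pendant vinyl group, by one-pot titanium-methylidene carbonyl methylenation and ring-closing metathesis: the ester carbon becomes C2, the internal vinyl carbon becomes C3, and the C2–C3 bond closes the oxane.
3. Enabling feature: in the oxane, ring oxygen O1 sits on the fully substituted C2 and C3 carries OH. This O1–C2–C3–OH array is the retron of a cyclic enol ether and, one oxidation level up, of an ester O1–C2(=O); the gem-dimethyl C6 favours closure.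
4. Ester ⇐ (1R,3S,4S)-4-bromo-3-chloro-4-methylcyclohexanecarboxylic acid (Diels–Alder of isoprene with a chiral acrylimide, then chlorohydrin formation and HBr) + (3S)-3-bromo-2-methylhex-5-en-2-ol (from L-allylglycine: Cα → C5, CO2H → C6, allyl → C4 and C3).
5. Ring order: cyclohexane first (Diels–Alder), oxane second (key step).

Key step: step 10

## Route

Step 1
Reactants: 1 L-allylglycine, (2S)-2-aminopent-4-enoic acid
Product: 2 (2S)-2-bromopent-4-enoic acid
Conditions: NaNO2, KBr, 2.5 M aq. HBr, −5 → 0 °C
Reagents that add atoms: hydrogen bromide, Br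
Why: Diazotization–bromination of an α-amino acid, in which the carboxylate displaces N2 to an α-lactone that bromide reopens, so two inversions give net retention and the (S) centre that becomes C5; the remote vinyl group should not react at 0 °C.

Step 2
Reactants: 2 (2S)-2-bromopent-4-enoic acid
Product: 3 methyl (2S)-2-bromopent-4-enoate
Conditions: MeOH, H2SO4 (cat.), 25 °C
Reagents that add atoms: methanol, CO
Why: Fischer esterification; the α-bromo stereocentre is not enolized under acid.

Step 3
Reactants: 3 methyl (2S)-2-bromopent-4-enoate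
Product: 4 (3S)-3-bromo-2-methylhex-5-en-2-ol
Conditions: MeMgBr (2.4 equiv), Et2O, −78 → −40 °C; pH 7 buffer at −40 °C
Reagents that add atoms: methylmagnesium bromide, C[Mg]Br
Why: Double Grignard addition to an α-halo ester gives the tertiary carbinol (the future C6 with its two methyl groups); kept cold, the bromomagnesium alkoxide should neither close to the epoxide nor enolize the C–Br centre.

Step 4
Reactants: 5 (4S)-4-benzyl-1,3-oxazolidin-2-one; 6 acryloyl chloride
Product: 7 (4S)-3-acryloyl-4-benzyl-1,3-oxazolidin-2-one
Conditions: Et3N, LiCl, THF, −20 → 25 °C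
Reagents that add atoms: none
Why: Lithium-chloride-assisted N-acylation of the oxazolidinone, the mild variant that avoids anionic polymerization of the acryloyl group.

Step 5
Reactants: 7 (4S)-3-acryloyl-4-benzyl-1,3-oxazolidin-2-one; 8 isoprene (2-methylbuta-1,3-diene)
Product: 9 (4S)-4-benzyl-3-[(1R)-4-methylcyclohex-3-ene-1-carbonyl]-1,3-oxazolidin-2-one
Conditions: Et2AlCl (1.4 equiv), CH2Cl2, −100 → −78 °C
Reagents that add atoms: none
Why: Lewis-acid-promoted Diels–Alder reaction in which Et2AlCl chelates both imide carbonyls (s-cis acryloyl), the benzyl group shields one face and isoprene adds to the other with "para" regiochemistry, which should set C1' as (R) and build the cyclohexane ring.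

Step 6
Reactants: 9 (4S)-4-benzyl-3-[(1R)-4-methylcyclohex-3-ene-1-carbonyl]-1,3-oxazolidin-2-one
Product: 10 (4S)-4-benzyl-3-[(1R,3S,4S)-3-chloro-4-hydroxy-4-methylcyclohexane-1-carbonyl]-1,3-oxazolidin-2-one
Conditions: trichloroisocyanuric acid (0.37 equiv), acetone/H2O 5:1, 0 → 25 °C
Reagents that add atoms: trichloroisocyanuric acid, O=C1N(Cl)C(=O)N(Cl)C(=O)N1Cl; water, O
Why: Chlorohydrin formation (cohalogenation) in which Cl+ adds axially to C3' on the face trans to the equatorial acyl group and water opens the β-chloro cation at the tertiary C4' in trans-diaxial (Fürst–Plattner), Markovnikov fashion, as in halohydrin formation from limonene; this should set C3' (S) and the C4' oxygen cis to the acyl group.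

Step 7
Reactants: 10 (4S)-4-benzyl-3-[(1R,3S,4S)-3-chloro-4-hydroxy-4-methylcyclohexane-1-carbonyl]-1,3-oxazolidin-2-one
Product: 11 (4S)-4-benzyl-3-[(1R,3S,4S)-4-bromo-3-chloro-4-methylcyclohexane-1-carbonyl]-1,3-oxazolidin-2-one
Conditions: HBr (gas, excess), CH2Cl2, 0 → 25 °C
Reagents that add atoms: hydrogen bromide, Br
Why: SN1 substitution of a tertiary alcohol by bromide in which the cation is bridged by the anti-periplanar axial chlorine, so bromide should enter axially anti to Cl with net retention at C4' (S); any alkene formed by E1 re-adds HBr through the same cation, and the imide is inert to HBr.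

Step 8
Reactants: 11 (4S)-4-benzyl-3-[(1R,3S,4S)-4-bromo-3-chloro-4-methylcyclohexane-1-carbonyl]-1,3-oxazolidin-2-one
Product: 13 (1R,3S,4S)-4-bromo-3-chloro-4-methylcyclohexane-1-carboxylic acid, via lithium percarboxylate 12 (not isolated)
Conditions: LiOH, 30% H2O2, THF/H2O 3:1, 0 °C; Na2SO3; then 1 M HCl
Reagents that add atoms: hydrogen peroxide (acting as LiOOH), OO
Why: Hydroperoxide cleavage of the N-acyloxazolidinone at the exocyclic carbonyl, then sulfite reduction of the percarboxylate; cold LiOOH should neither epimerize C1' nor eliminate the chlorine-deactivated tertiary bromide, and the auxiliary is recovered.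

Step 9
Reactants: 13 (1R,3S,4S)-4-bromo-3-chloro-4-methylcyclohexane-1-carboxylic acid; 4 (3S)-3-bromo-2-methylhex-5-en-2-ol
Product: 15 (3S)-3-bromo-2-methylhex-5-en-2-yl (1R,3S,4S)-4-bromo-3-chloro-4-methylcyclohexane-1-carboxylate, via acid chloride 14 (not isolated)
Conditions: (COCl)2, DMF (cat.), CH2Cl2, 0 → 25 °C, evaporate; then 4, DMAP (2 equiv), CH2Cl2, 25 → 40 °C
Reagents that add atoms: oxalyl chloride, O=C(Cl)C(=O)Cl
Why: Acylation of a tertiary alcohol by an acid chloride under nucleophilic catalysis (acylpyridinium from DMAP), in which oxalyl chloride supplies only the chlorine of 14 that is lost again on acylation; no alkoxide is formed, so the bromohydrin should not close to its epoxide, and this step makes the O1–C2 bond at the ester oxidation level.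

Step 10
Reactants: 15 (3S)-3-bromo-2-methylhex-5-en-2-yl (1R,3S,4S)-4-bromo-3-chloro-4-methylcyclohexane-1-carboxylate
Product: 17 (3S)-3-bromo-6-[(1R,3S,4S)-4-bromo-3-chloro-4-methylcyclohexyl]-2,2-dimethyl-3,4-dihydro-2H-pyran, via acyclic enol ether 16 (not isolated)
Conditions: Tebbe reagent Cp2Ti(μ-Cl)(μ-CH2)AlMe2 (4 equiv), pyridine (cat.), THF, −40 → 25 °C; then 65 °C; filtration through basic alumina
Reagents that add atoms: Tebbe reagent Cp2Ti(μ-Cl)(μ-CH2)AlMe2, C[Al](C)C[Ti](Cl)(C1C=CC=C1)C1C=CC=C1
Why: The titanium methylidene Cp2Ti=CH2 released from the Tebbe reagent first methylenates the ester carbonyl through an oxatitanacyclobutane to give the 2-alkoxy-1-alkene 16; on heating, the same tetravalent titanium methylidene adds to the terminal vinyl group, the titanacyclobutane loses ethene to leave a titanium alkylidene at the future C3, and this closes onto the enol ether C=C and cycloreverts to 17, so that the former ester carbon (C2) and the former internal vinyl carbon (C3) are joined, while the methylene carbon that the reagent had put into 16 leaves again and no atom of the reagent stays in 17. The closest known reaction type is the one-pot Tebbe-mediated conversion of olefinic esters into cyclic enol ethers (carbonyl methylenation followed by ring-closing olefin metathesis), established on alkyl esters that carry an allyl group two carbons from the ester oxygen and close to this kind of six-membered enol ether. The oxane is closed as a six-membered ring by ring-closing metathesis ([2+2]/retro-[2+2] through a bicyclic titanacyclobutane), helped by the gem-dimethyl group at C6 (Thorpe–Ingold effect). No stereocentre is formed; the step creates the trigonal C2=C3 pair on which the allylglycine-derived C5 centre then controls C3 and C2 in step 11. The selectivity needed is chemoselectivity: the titanium carbene is nucleophilic and non-reducing, so it should react only with the ester C=O and the monosubstituted alkene and leave the C–Br and C–Cl bonds alone, whereas olefination systems based on low-valent metals would cause reductive β-elimination of the β-bromo ester; THF and pyridine keep the aluminium by-product from ionizing the tertiary bromide.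

Step 11
Reactants: 17 (3S)-3-bromo-6-[(1R,3S,4S)-4-bromo-3-chloro-4-methylcyclohexyl]-2,2-dimethyl-3,4-dihydro-2H-pyran
Product: 19 (2S,3S,5S)-5-bromo-2-[(1R,3S,4S)-4-bromo-3-chloro-4-methylcyclohexyl]-2,6,6-trimethyloxan-3-ol (the target), via enol ether epoxide 18 (not isolated)
Conditions: dimethyldioxirane (1.1 equiv, acetone-depleted solution), CH2Cl2, −78 °C; volatiles removed cold; then MeMgCl (5 equiv), THF, −78 → 0 °C; pH 7 buffer
Reagents that add atoms: dimethyldioxirane, CC1(C)OO1; methylmagnesium chloride, C[Mg]Cl
Why: Epoxidation of the electron-rich enol ether should occur anti to the pseudoaxial C6 methyl group (the face trans to the pseudoequatorial C5 bromine), and the Grignard reagent then opens the epoxide at the ketal carbon C2 with inversion (trans-diaxial, Fürst–Plattner), the reaction type used to make C-glycosides from 1,2-anhydro sugars; this sets C3 (S) and C2 (S) with OH and CH3 trans-diaxial and the cyclohexyl group equatorial.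

## Compound list

1 | L-allylglycine, (2S)-2-aminopent-4-enoic acid | N[C@@H](CC=C)C(=O)O | starting material
2 | (2S)-2-bromopent-4-enoic acid | Br[C@@H](CC=C)C(=O)O | intermediate
3 | methyl (2S)-2-bromopent-4-enoate | Br[C@@H](CC=C)C(=O)OC | intermediate
4 | (3S)-3-bromo-2-methylhex-5-en-2-ol | CC(C)(O)[C@@H](Br)CC=C | intermediate
5 | (4S)-4-benzyl-1,3-oxazolidin-2-one | O=C1N[C@@H](Cc2ccccc2)CO1 | starting material
6 | acryloyl chloride | C=CC(=O)Cl | starting material
7 | (4S)-3-acryloyl-4-benzyl-1,3-oxazolidin-2-one | C=CC(=O)N1[C@@H](Cc2ccccc2)COC1=O | intermediate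
8 | isoprene, 2-methylbuta-1,3-diene | C=CC(C)=C | starting material
9 | (4S)-4-benzyl-3-[(1R)-4-methylcyclohex-3-ene-1-carbonyl]-1,3-oxazolidin-2-one | CC1=CC[C@@H](CC1)C(=O)N1[C@@H](Cc2ccccc2)COC1=O | intermediate
10 | (4S)-4-benzyl-3-[(1R,3S,4S)-3-chloro-4-hydroxy-4-methylcyclohexane-1-carbonyl]-1,3-oxazolidin-2-one | O=C([C@@H]1CC[C@](C)(O)[C@@H](Cl)C1)N1[C@@H](Cc2ccccc2)COC1=O | intermediate
11 | (4S)-4-benzyl-3-[(1R,3S,4S)-4-bromo-3-chloro-4-methylcyclohexane-1-carbonyl]-1,3-oxazolidin-2-one | O=C([C@@H]1CC[C@](C)(Br)[C@@H](Cl)C1)N1[C@@H](Cc2ccccc2)COC1=O | intermediate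
12 | lithium (1R,3S,4S)-4-bromo-3-chloro-4-methylcyclohexane-1-carboperoxoate | [Li+].[O-]OC(=O)[C@@H]1CC[C@](C)(Br)[C@@H](Cl)C1 | intermediate
13 | (1R,3S,4S)-4-bromo-3-chloro-4-methylcyclohexane-1-carboxylic acid | OC(=O)[C@@H]1CC[C@](C)(Br)[C@@H](Cl)C1 | intermediate
14 | (1R,3S,4S)-4-bromo-3-chloro-4-methylcyclohexane-1-carbonyl chloride | ClC(=O)[C@@H]1CC[C@](C)(Br)[C@@H](Cl)C1 | intermediate
15 | (3S)-3-bromo-2-methylhex-5-en-2-yl (1R,3S,4S)-4-bromo-3-chloro-4-methylcyclohexane-1-carboxylate | CC(C)(OC(=O)[C@@H]1CC[C@](C)(Br)[C@@H](Cl)C1)[C@@H](Br)CC=C | intermediate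
16 | (1S,2S,4R)-1-bromo-4-(1-{[(3S)-3-bromo-2-methylhex-5-en-2-yl]oxy}ethenyl)-2-chloro-1-methylcyclohexane | CC(C)(OC(=C)[C@@H]1CC[C@](C)(Br)[C@@H](Cl)C1)[C@@H](Br)CC=C | intermediate
17 | (3S)-3-bromo-6-[(1R,3S,4S)-4-bromo-3-chloro-4-methylcyclohexyl]-2,2-dimethyl-3,4-dihydro-2H-pyran | CC1(C)OC(=CC[C@@H]1Br)[C@@H]1CC[C@](C)(Br)[C@@H](Cl)C1 | intermediate
18 | (1R,4S,6S)-4-bromo-1-[(1R,3S,4S)-4-bromo-3-chloro-4-methylcyclohexyl]-3,3-dimethyl-2,7-dioxabicyclo[4.1.0]heptane | CC1(C)O[C@@]2([C@@H]3CC[C@](C)(Br)[C@@H](Cl)C3)O[C@H]2C[C@@H]1Br | intermediate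
19 | (2S,3S,5S)-5-bromo-2-[(1R,3S,4S)-4-bromo-3-chloro-4-methylcyclohexyl]-2,6,6-trimethyloxan-3-ol | CC1(C)O[C@@](C)([C@@H]2CC[C@](C)(Br)[C@@H](Cl)C2)[C@@H](O)C[C@@H]1Br | target

## Step count and risks

Total step count: 11.
Longest linear sequence: 8 steps (steps 4–11, from 5 to 19); the second branch (steps 1–3) joins at step 9.

**Step 11.** What may go wrong: the epoxide may open through a free oxocarbenium ion before the methyl group arrives, with loss of anti stereospecificity at the crowded ketal carbon or a 1,2-hydride shift to a C3 ketone. The fallback sets out from 17 and comes back at 19, and moves stereocontrol at C2 from epoxide opening to an acyclic carbonyl addition. Compound 17 is oxidized with dimethyldioxirane as before, but the epoxide is hydrolysed (wet THF, pH 7) to the open-chain α-hydroxy ketone (2S,4S)-4-bromo-1-[(1R,3S,4S)-4-bromo-3-chloro-4-methylcyclohexyl]-2,5-dihydroxy-5-methylhexan-1-one F1, the crowded hemiketal being expected to collapse to the ketone. TESCl and imidazole in DMF at 0 °C should silylate only the secondary hydroxyl, giving the α-silyloxy ketone (2S,4S)-4-bromo-1-[(1R,3S,4S)-4-bromo-3-chloro-4-methylcyclohexyl]-5-hydroxy-5-methyl-2-(triethylsilyloxy)hexan-1-one F2. MeLi with CeCl3 in THF at −78 °C should add under Felkin–Anh control (silyloxy group anti to the incoming methyl, no chelation), placing CH3 and the C3 oxygen anti as in the target and giving the tertiary carbinol (2S,3S,5S)-5-bromo-2-[(1R,3S,4S)-4-bromo-3-chloro-4-methylcyclohexyl]-6-methyl-3-(triethylsilyloxy)heptane-2,6-diol F3. TfOH (cat.) in (CF3)2CHOH/CH2Cl2 at 0 °C should ionize the C6 hydroxyl with anchimeric help from the C5 bromine, the C2 hydroxyl should open the bromonium ion at the tertiary carbon (the closing event of a 6-endo bromoetherification), and the silyl group is lost in the same operation to give 19.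

**Step 10.** What may go wrong: methylenation of the hindered tert-alkyl ester or the metathesis stage may stall, and the aluminium component may ionize or eliminate the tertiary bromide during prolonged heating. The fallback sets out from 15 and comes back at 17, and splits the cascade into two reactions with different metal carbenes and without aluminium. Cp2TiMe2 in toluene/THF at 65 °C in the dark methylenates the ester so that the acyclic enol ether 16 can be isolated. Ring-closing metathesis of 16 with the second-generation Grubbs catalyst RuCl2(=CHPh)(PCy3)(H2IMes) in benzene at 60 °C should then close 17 with loss of ethene. No new compound is made (F0).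

**Step 9.** What may go wrong: acylation of the crowded tertiary hydroxyl may be slow, which gives time for ketene formation from the acid chloride (epimerization at C1') and for closure of the bromohydrin to its epoxide. The fallback sets out from 4 and 13 and comes back at 15, and reverses the polarity of ester formation. Alcohol 4 is converted with Cl3CCN and DBU (cat.) in CH2Cl2 at −20 °C into (3S)-3-bromo-2-methylhex-5-en-2-yl 2,2,2-trichloroethanimidate F4. F4 is then stirred with acid 13 in cyclohexane/CH2Cl2 at 25 °C (BF3·OEt2 cat. if needed): the protonated imidate leaves as trichloroacetamide, the tertiary cation is bridged by the neighbouring bromine, and the carboxylate opens this bromonium ion at the tertiary carbon, so the ester forms by O-alkylation with the C–Br stereocentre untouched.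

## Further compounds

F1 | step 11 | (2S,4S)-4-bromo-1-[(1R,3S,4S)-4-bromo-3-chloro-4-methylcyclohexyl]-2,5-dihydroxy-5-methylhexan-1-one | CC(C)(O)[C@@H](Br)C[C@H](O)C(=O)[C@@H]1CC[C@](C)(Br)[C@@H](Cl)C1
F2 | step 11 | (2S,4S)-4-bromo-1-[(1R,3S,4S)-4-bromo-3-chloro-4-methylcyclohexyl]-5-hydroxy-5-methyl-2-(triethylsilyloxy)hexan-1-one | CC(C)(O)[C@@H](Br)C[C@H](O[Si](CC)(CC)CC)C(=O)[C@@H]1CC[C@](C)(Br)[C@@H](Cl)C1
F3 | step 11 | (2S,3S,5S)-5-bromo-2-[(1R,3S,4S)-4-bromo-3-chloro-4-methylcyclohexyl]-6-methyl-3-(triethylsilyloxy)heptane-2,6-diol | CC(C)(O)[C@@H](Br)C[C@H](O[Si](CC)(CC)CC)[C@@](C)(O)[C@@H]1CC[C@](C)(Br)[C@@H](Cl)C1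
F0 | step 10 | none | none
F4 | step 9 | (3S)-3-bromo-2-methylhex-5-en-2-yl 2,2,2-trichloroethanimidate | CC(C)(OC(=N)C(Cl)(Cl)Cl)[C@@H](Br)CC=C
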